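**Assumption:** the given SMILES encodes the (2R)-flavanone, and 7-hydroxy-4H-chromen-4-one and the ligand (S)-t-BuPyOx are bought. This route is designed from known reaction classes and has not been run on these exact substrates.

## Retrosynthetic overview

1. Target ⇒ its 7-O-TIPS ether (final buffered desilylation).
2. C2–aryl bond ⇒ Pd(II)/(S)-t-BuPyOx asymmetric conjugate addition of the B-ring arylboronic acid to a 7-silyloxychromone; this is the only stereo-defining step and sets C2 as R.
3. Arylboronic acid ⇒ 6-bromo-2,2-dimethyl-8-prenyl-2H-chromene by Br/Li exchange and borylation.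
4. Bromochromene ⇒ 4-bromo-2-prenylphenol (propargyl ether, then Claisen/6π-electrocyclisation) ⇒ 4-bromophenol and prenyl bromide.
5. Ring order: the benzopyranone (A/C rings) is purchased intact; the chromene pyran ring is formed in step 3; the coupling forms no ring.

## Route

**Step 1**
Reactants: **1** 4-bromophenol; **2** prenyl bromide (1-bromo-3-methylbut-2-ene)
Product: **3** 4-bromo-2-(3-methylbut-2-en-1-yl)phenol
Conditions: NaH, PhMe, 0 °C → rt; then **2**, rt
Reagents that add atoms: prenyl bromide (**2**), CC(C)=CCBr
Why: Ortho-selective C-alkylation of a tight sodium phenoxide ion pair in a non-polar solvent; the para position is blocked by Br, and O-prenyl and diprenyl by-products are removed by chromatography.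

**Step 2**
Reactants: **3**; **4** 3-chloro-3-methylbut-1-yne
Product: **5** 4-bromo-1-[(2-methylbut-3-yn-2-yl)oxy]-2-(3-methylbut-2-en-1-yl)benzene
Conditions: DBU, CuCl2·2H2O (cat.), MeCN, 0 °C → rt
Reagents that add atoms: 3-chloro-3-methylbut-1-yne (**4**), C#CC(C)(C)Cl
Why: Cu-catalysed propargylic O-alkylation of the phenol, which tolerates the tertiary propargylic centre and the ortho substituent.

**Step 3**
Reactants: **5**
Product: **6** 6-bromo-2,2-dimethyl-8-(3-methylbut-2-en-1-yl)-2H-chromene
Conditions: o-xylene, 140 °C
Reagents that add atoms: none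
Why: Aryl propargyl ether Claisen rearrangement to the only free ortho position, then tautomerisation, 1,5-H shift and oxa-6π electrocyclisation to the 2,2-dimethylchromene; the aryl bromide and prenyl group are thermally inert.

**Step 4**
Reactants: **6**; **7** triisopropyl borate
Product: **8** [2,2-dimethyl-8-(3-methylbut-2-en-1-yl)-2H-chromen-6-yl]boronic acid
Conditions: **7**, THF, −78 °C; n-BuLi added dropwise (in situ quench); → 0 °C; aq. NH4Cl (pH ≈ 5)
Reagents that add atoms: triisopropyl borate (**7**), CC(C)OB(OC(C)C)OC(C)C; water, O (boronate hydrolysis)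
Why: Br/Li exchange with immediate borate trapping at −78 °C outcompetes benzylic/allylic deprotonation, and the mild hydrolysis leaves the acid-sensitive alkenes intact.

**Step 5**
Reactants: **9** 7-hydroxy-4H-chromen-4-one; **10** triisopropylsilyl chloride
Product: **11** 7-[(triisopropylsilyl)oxy]-4H-chromen-4-one
Conditions: TIPSCl, imidazole, DMF, rt
Reagents that add atoms: TIPSCl (**10**), CC(C)[Si](Cl)(C(C)C)C(C)C
Why: Standard phenol silylation; the bulky TIPS ether masks the acidic phenol and should survive the warm aqueous conditions of step 6.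

**Step 6**
Reactants: **11**; **8** (1.5–2 equiv)
Product: **12** (2R)-2-[2,2-dimethyl-8-(3-methylbut-2-en-1-yl)-2H-chromen-6-yl]-7-[(triisopropylsilyl)oxy]-2,3-dihydro-4H-chromen-4-one
Conditions: Pd(OCOCF3)2 (5 mol %), (S)-t-BuPyOx (6 mol %), NH4PF6 (30 mol %), H2O (5 equiv), ClCH2CH2Cl, 60 °C
Reagents that add atoms: none beyond reactants **8** and **11** (the C3–H comes from water)
Why: Pd(II)-catalysed asymmetric conjugate addition of an arylboronic acid to a chromone (transmetalation, enantio-determining insertion, protonolysis of the Pd enolate). By analogy with the (S)-ligand/(R)-β-aryl ketone outcome for cyclic enones, the (S)-ligand should give the (2R)-flavanone; confirm configuration and ee by chiral HPLC and CD.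

**Step 7**
Reactants: **12**
Product: **13** ent-abyssinone III, (2R)-7-hydroxy-2-[2,2-dimethyl-8-(3-methylbut-2-en-1-yl)-2H-chromen-6-yl]-2,3-dihydro-4H-chromen-4-one
Conditions: TBAF/AcOH (1:1), THF, 0 °C
Reagents that add atoms: none
Why: Fluoride cleavage of the aryl silyl ether; acetic acid buffering avoids the basic conditions that would racemise C2 by retro-oxa-Michael ring opening, and no acid strong enough to hydrate the prenyl or chromene alkenes is present.

## Compound list

1 | 4-bromophenol | Oc1ccc(Br)cc1 | starting material
2 | prenyl bromide | CC(C)=CCBr | starting material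
3 | 4-bromo-2-(3-methylbut-2-en-1-yl)phenol | CC(C)=CCc1cc(Br)ccc1O | intermediate
4 | 3-chloro-3-methylbut-1-yne | C#CC(C)(C)Cl | starting material
5 | 4-bromo-1-[(2-methylbut-3-yn-2-yl)oxy]-2-(3-methylbut-2-en-1-yl)benzene | CC(C)=CCc1cc(Br)ccc1OC(C)(C)C#C | intermediate
6 | 6-bromo-2,2-dimethyl-8-(3-methylbut-2-en-1-yl)-2H-chromene | CC(C)=CCc1cc(Br)cc2c1OC(C)(C)C=C2 | intermediate
7 | triisopropyl borate | CC(C)OB(OC(C)C)OC(C)C | starting material
8 | [2,2-dimethyl-8-(3-methylbut-2-en-1-yl)-2H-chromen-6-yl]boronic acid | CC(C)=CCc1cc(B(O)O)cc2c1OC(C)(C)C=C2 | intermediate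
9 | 7-hydroxy-4H-chromen-4-one | O=c1ccoc2cc(O)ccc12 | starting material
10 | triisopropylsilyl chloride | CC(C)[Si](Cl)(C(C)C)C(C)C | starting material
11 | 7-[(triisopropylsilyl)oxy]-4H-chromen-4-one | O=c1ccoc2cc(O[Si](C(C)C)(C(C)C)C(C)C)ccc12 | intermediate
12 | (2R)-2-[2,2-dimethyl-8-(3-methylbut-2-en-1-yl)-2H-chromen-6-yl]-7-[(triisopropylsilyl)oxy]chroman-4-one | CC(C)=CCc1cc([C@H]2CC(=O)c3ccc(O[Si](C(C)C)(C(C)C)C(C)C)cc3O2)cc2c1OC(C)(C)C=C2 | intermediate
13 | ent-abyssinone III, (2R)-7-hydroxy-2-[2,2-dimethyl-8-(3-methylbut-2-en-1-yl)-2H-chromen-6-yl]chroman-4-one | CC(C)=CCc1cc([C@H]2CC(=O)c3ccc(O)cc3O2)cc2c1OC(C)(C)C=C2 | target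

## Summary

**Total steps:** 7 (convergent).
**Longest linear sequence:** 6 (steps 1 → 2 → 3 → 4 → 6 → 7; step 5 is a one-step side branch).

**Three steps most likely to fail, with fallbacks:**

1. **Step 6 (asymmetric conjugate addition).** Risks are alkene interference with cationic Pd(II), protodeboronation, and lower ee with an electron-rich arylboronic acid. Fallback: form ring C last by organocatalysis.
   - Convert bromide **6** to the aldehyde (n-BuLi, then DMF).
   - Knoevenagel-condense it with tert-butyl 3-[2-hydroxy-4-(silyloxy)phenyl]-3-oxopropanoate.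
   - Cyclise by a cinchona-alkaloid thiourea-catalysed intramolecular oxa-Michael addition (the pseudo-enantiomeric catalyst that gives 2R).
   - Cleave the ester and decarboxylate with TsOH, then desilylate.

2. **Step 1 (ortho C-prenylation).** Risks are O-alkylation, diprenylation and a modest yield. Fallback: start from 4-bromo-2-iodophenol, build the chromene first (as in steps 2–3), then install the prenyl group by chemoselective Stille coupling at the C–I bond with tributyl(3-methylbut-2-enyl)stannane.

3. **Step 4 (lithiation–borylation).** Risks are deprotonation of the doubly activated ArCH2 and protodeboronation of the electron-rich boronic acid on isolation. Fallback: Pd-catalysed Miyaura borylation of **6** with B2pin2 to the pinacol boronate, used directly in a Rh(I)/chiral diene-catalysed asymmetric 1,4-addition to **11**.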